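**Assumption:** the target has no stereocentre (the quaternary carbon carries two identical prenyl groups), so it is achiral and no enantioselective step is needed. The SMILES shows one tautomer of a freely equilibrating chelated β-triketone.

## Retrosynthetic overview

1. The carbocycle is bought as phloroglucinol 1; benzoyl chloride 2 adds the aryl ketone to give 3 (Friedel–Crafts C–C bond).
2. Three C–C disconnections lead to prenyl bromide 4: one-pot C-triprenylation of 3 (through 5 and 6) dearomatises the ring and creates the gem-diprenyl carbon of 7.
3. Key disconnection, made last: the pyran O–CMe2 bond. Dienol 7 loses H2 to dienyl quinone methide 8, whose oxa-6π closure gives target 9.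
4. Ring order: benzene ring (bought), then dearomatised cyclohexadienone (step 2), then 2H-pyran (step 3).

Ring numbering of 7 used below: C1 ring carbonyl, C2 benzoyl-bearing carbon, C3 chelated enol carbon, C4 mono-prenyl carbon, C5 free enol carbon, C6 gem-diprenyl carbon; O3 and O5 are the oxygens on C3 and C5.

## Route

Step 1
Reactants: 1 phloroglucinol (benzene-1,3,5-triol); 2 benzoyl chloride
Product: 3 2,4,6-trihydroxybenzophenone
Conditions: AlCl3 (4 equiv), PhNO2, 65 °C; then ice/2 M HCl
Reagents that add atoms: benzoyl chloride, O=C(Cl)c1ccccc1
Why: Friedel–Crafts acylation of the strongly activated triol, in which the AlCl3-complexed aryl ketone product is deactivated towards a second acylation and any aryl benzoate formed is carried on by Fries rearrangement under the same conditions; no stereocentre is formed.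

Step 2
Reactants: 3 2,4,6-trihydroxybenzophenone; 4 prenyl bromide (1-bromo-3-methylbut-2-ene)
Product: 7 2-benzoyl-3,5-dihydroxy-4,6,6-tris(3-methylbut-2-en-1-yl)cyclohexa-2,4-dien-1-one, via 3-prenyl ketone 5 (not isolated), via 3,5-diprenyl ketone 6 (not isolated)
Conditions: 4 (3.2 equiv), liq. NH3/Et2O, −40 °C; then 2 M HCl
Reagents that add atoms: prenyl bromide, CC(C)=CCBr
Why: Lupulone-type exhaustive C-prenylation (SN2 at the primary carbon of 4 by the ambident ammonium phenoxide, C-selective in hydrogen-bonding liquid NH3), in which the two free ring carbons react first (5, then 6) and the third alkylation dearomatises at a prenyl-bearing carbon and not at the benzoyl-bearing one, after which the acidic dienol 7 sits as a poorly nucleophilic ammonium salt; the new quaternary carbon carries two identical groups, so no stereocentre is set.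

Step 3
Reactants: 7 2-benzoyl-3,5-dihydroxy-4,6,6-tris(3-methylbut-2-en-1-yl)cyclohexa-2,4-dien-1-one
Product: 9 6-benzoyl-7-hydroxy-2,2-dimethyl-8,8-bis(3-methylbut-2-en-1-yl)-2H-chromen-5(8H)-one (target CNP0138894.0), via dienyl quinone methide 8 (not isolated)
Conditions: DDQ (1.05 equiv), degassed PhMe, 0 °C → rt, Ar, dark
Reagents that add atoms: none
Why: Proposed new method: base-free, two-electron (hydride-transfer) dehydrogenative cycloetherification of a dearomatised tris-prenyl β-triketone, in which DDQ takes hydride only from the CH2 of the C4 prenyl group (the one CH2 whose cation is stabilised by the free O5 enol, the gem-prenyl CH2 groups being on an sp3 carbon), loss of the O5 proton gives quinone methide 8 whose C5 carbonyl is a non-enolisable ketone lying s-cis to the diene while O3 stays locked as the hydrogen-bonded enol of the benzoyl chelate in non-polar toluene, so thermal oxa-6π electrocyclisation forms the O5–CMe2 bond and the 2H-pyran, and the contact ion pair in toluene collapses before a free enoxyl radical could cyclise 5-exo onto a gem-prenyl group (the path one-electron oxidants open on such substrates); the closest known reaction type is the DDQ oxidative cyclisation of ortho-prenylphenols to 2,2-dimethyl-2H-chromenes, and no stereocentre is formed.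

## Compound list

1 | phloroglucinol (benzene-1,3,5-triol) | Oc1cc(O)cc(O)c1 | starting material
2 | benzoyl chloride | O=C(Cl)c1ccccc1 | starting material
3 | 2,4,6-trihydroxybenzophenone, (2,4,6-trihydroxyphenyl)(phenyl)methanone | O=C(c1ccccc1)c1c(O)cc(O)cc1O | intermediate
4 | prenyl bromide (1-bromo-3-methylbut-2-ene) | CC(C)=CCBr | starting material
5 | 3-prenyl ketone, phenyl[2,4,6-trihydroxy-3-(3-methylbut-2-en-1-yl)phenyl]methanone | O=C(c1ccccc1)c1c(O)cc(O)c(CC=C(C)C)c1O | intermediate
6 | 3,5-diprenyl ketone, phenyl[2,4,6-trihydroxy-3,5-bis(3-methylbut-2-en-1-yl)phenyl]methanone | O=C(c1ccccc1)c1c(O)c(CC=C(C)C)c(O)c(CC=C(C)C)c1O | intermediate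
7 | 2-benzoyl-3,5-dihydroxy-4,6,6-tris(3-methylbut-2-en-1-yl)cyclohexa-2,4-dien-1-one (benzoyl analogue of lupulone) | O=C1C(C(=O)c2ccccc2)=C(O)C(CC=C(C)C)=C(O)C1(CC=C(C)C)CC=C(C)C | intermediate
8 | dienyl quinone methide, 2-benzoyl-3-hydroxy-4-(3-methylbut-2-en-1-ylidene)-6,6-bis(3-methylbut-2-en-1-yl)cyclohex-2-ene-1,5-dione, exocyclic alkene drawn with the dienyl arm on the C5 side | O=C1C(C(=O)c2ccccc2)=C(O)/C(=C/C=C(C)C)C(=O)C1(CC=C(C)C)CC=C(C)C | intermediate
9 | 6-benzoyl-7-hydroxy-2,2-dimethyl-8,8-bis(3-methylbut-2-en-1-yl)-2H-chromen-5(8H)-one (achiral) | CC(C)=CCC1(CC=C(C)C)C(O)=C(C(=O)c2ccccc2)C(=O)C2=C1OC(C)(C)C=C2 | target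

## Summary and risks

Total step count: 3. Longest linear sequence: 3.

**Most likely to fail, 1: step 3 (the proposed new step).** The risks are closure of 8 through O3 instead of O5 (the regioisomeric pyran with its oxygen next to the benzoyl-bearing carbon), one-electron chemistry leading to radical cyclisation onto a gem-prenyl group, and over-oxidation. The regioselectivity argument is mechanistic reasoning, not a demonstrated result.

The fallback uses only known reaction types. It sets out from 3 and comes back to the route at 9. Copper-catalysed O-alkylation of the non-chelated, most acidic para hydroxyl of 3 with 3-chloro-3-methylbut-1-yne (CuCl2·2H2O 1 mol %, DBU, MeCN, 0 °C) gives (2,6-dihydroxy-4-((2-methylbut-3-yn-2-yl)oxy)phenyl)(phenyl)methanone F3. Heating this in xylene at 140 °C (aryl propargyl ether Claisen rearrangement, 1,5-hydrogen shift, oxa-6π closure) gives (5,7-dihydroxy-2,2-dimethyl-2H-chromen-6-yl)(phenyl)methanone F4. The pyran oxygen is then fixed para to the benzoyl group because the two ortho carbons are equivalent. Treatment with prenyl bromide 4 (2.2 equiv) in liq. NH3/Et2O at −40 °C alkylates the only free ring carbon twice, by way of (5,7-dihydroxy-2,2-dimethyl-8-(3-methylbut-2-en-1-yl)-2H-chromen-6-yl)(phenyl)methanone F5, and the second alkylation dearomatises the ring to give 9.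

**Most likely to fail, 2: step 2.** The one-pot triple alkylation gives under-alkylated (5, 6), tetra-prenylated and O-prenylated by-products, so the isolated yield of 7 is likely to be modest (roughly 35–50 %) and the purification demanding.

The fallback sets out from 3 and comes back to the route at 7. Alkylation of 3 with 4 (2.1 equiv) in 10 % aq. KOH at 0 °C is stopped at the aromatic 3,5-diprenyl ketone 6, which is isolated. The third prenyl group is then added by a dearomative Tsuji–Trost reaction with tert-butyl (3-methylbut-2-en-1-yl) carbonate F2 (made from prenol and Boc2O with catalytic DMAP) and Pd(PPh3)4 (5 mol %, a zerovalent palladium source) in THF at 0 °C → rt. The π-prenyl palladium electrophile is attacked at its unsubstituted terminus by the carbon of the phenoxide, and the tert-butoxide released on decarboxylation is the only base. This gives 7.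

**Most likely to fail, 3: step 1.** The risks are O-benzoylation or double acylation and the awkward removal of nitrobenzene.

The fallback sets out from 1 and comes back to the route at 3. A Hoesch reaction of 1 with benzonitrile (ZnCl2, dry HCl gas, Et2O, 0 °C) precipitates (2,4,6-trihydroxyphenyl)(phenyl)methaniminium chloride F1, which stops cleanly at mono-acylation. Boiling this salt in water hydrolyses it to 3.

## Further compounds

F1 | step 1 | (2,4,6-trihydroxyphenyl)(phenyl)methaniminium chloride | [NH2+]=C(c1ccccc1)c1c(O)cc(O)cc1O.[Cl-]
F2 | step 2 | tert-butyl (3-methylbut-2-en-1-yl) carbonate | CC(C)=CCOC(=O)OC(C)(C)C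
F3 | step 3 | (2,6-dihydroxy-4-((2-methylbut-3-yn-2-yl)oxy)phenyl)(phenyl)methanone | O=C(c1ccccc1)c1c(O)cc(OC(C)(C)C#C)cc1O
F4 | step 3 | (5,7-dihydroxy-2,2-dimethyl-2H-chromen-6-yl)(phenyl)methanone | O=C(c1ccccc1)c1c(O)cc2OC(C)(C)C=Cc2c1O
F5 | step 3 | (5,7-dihydroxy-2,2-dimethyl-8-(3-methylbut-2-en-1-yl)-2H-chromen-6-yl)(phenyl)methanone | O=C(c1ccccc1)c1c(O)c(CC=C(C)C)c2OC(C)(C)C=Cc2c1O
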